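Retrosynthetic cuts, in order: Cα=Cβ of the cinnamic acid (to ArCHO and malonic acid), C4'–O (to C4'–B), C3'–C4' together with C5'–C6' in one operation, C3'–B, and C1'–C2' (benzylic chloride plus propynyl metal).
Enabling feature (chain numbered from C1', the benzylic CH2, to C7', the CMe2 carbon): the acetoxy carbon C4' is bonded to the sp2 carbon C3' and to C5'H2. C5' carries the C6'=C7' 2-methylpropenyl group, so C4'–C5' is a two-carbon vinylboron unit that accepts one alkenyl group on each carbon.
Forward: the benzene ring (ring A) is bought with its substitution pattern in place, and no ring of the target is formed. The chain grows C1'–C3' (alkyne, hydrozirconation, boronate), then C4'–C7' in the three-component coupling. B → OH → OAc, release of CHO and the two-carbon extension to the acid follow.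
Stereochemistry: C2'=C3' (E) comes from syn hydrozirconation and is kept through stereoretentive I, Li, B and 1,2-shift events. C4' (R) comes from the chiral bisphosphine on palladium and is carried through a stereoretentive oxidation. The cinnamate E olefin comes from the decarboxylative condensation.

Key step: step 7

Assumption: the (Sp,S'p) ligand enantiomer is taken to give 4R, by analogy with aryl- and alkenyl-migrating cases in which the migrating group and the CH2 arm hold the same CIP ranks. The sense is checked on alcohol 15 by Mosher ester analysis, and the commercial mirror-image ligand is used if it proves opposite.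

Step 1
Reactants: 1 3-(chloromethyl)-4-methoxybenzaldehyde
Product: 2 2-[3-(chloromethyl)-4-methoxyphenyl]-1,3-dioxolane
Conditions: (Me3SiOCH2)2 (1.2 equiv), Me3SiOTf (cat.), CH2Cl2, −78 to −20 °C; pyridine quench
Reagents that add atoms: 1,2-bis(trimethylsilyloxy)ethane, C[Si](C)(C)OCCO[Si](C)(C)C
Why: Noyori acetalization exchanges the aldehyde oxygen for the bis-silylated glycol at low temperature with no free alcohol, water or strong protic acid, so the solvolysis-prone o-methoxybenzylic chloride should survive while the formyl group is masked for the organometallic steps ahead.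

Step 2
Reactants: 2 2-[3-(chloromethyl)-4-methoxyphenyl]-1,3-dioxolane; 3 prop-1-yn-1-ylmagnesium bromide
Product: 4 2-[3-(but-2-yn-1-yl)-4-methoxyphenyl]-1,3-dioxolane
Conditions: 3 (1.3 equiv, THF solution), CuBr·SMe2 (10 mol %), THF, 0 to 50 °C
Reagents that add atoms: none
Why: Copper-catalysed sp3–sp cross-coupling of an alkynyl Grignard reagent with an activated benzylic halide (substitution through an alkynylcuprate) is the standard entry to 1-aryl-2-alkynes, the dioxolane is inert to the reagent, and the small excess of 3 limits base-induced alkyne-to-allene isomerisation.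

Step 3
Reactants: 4 2-[3-(but-2-yn-1-yl)-4-methoxyphenyl]-1,3-dioxolane
Product: 6 2-{3-[(2E)-3-iodobut-2-en-1-yl]-4-methoxyphenyl}-1,3-dioxolane, via alkenylzirconocene chloride 5 (not isolated)
Conditions: Cp2Zr(H)Cl (2 equiv), THF, rt to 45 °C, dark; then I2, THF, −78 to 0 °C
Reagents that add atoms: iodine, [I][I]; Cp2Zr(H)Cl, [H][Zr](Cl)(C1C=CC=C1)C1C=CC=C1 (zirconocene unit of 5 only)
Why: Hydrozirconation adds Zr–H syn, excess hydride with gentle warming lets the regioisomers equilibrate toward zirconium on the less hindered methyl-bearing C3', and iododezirconation goes with retention, so the target's C2'=C3' geometry (CH3 cis to C1') is set here and any minor regioisomer can be removed at the stable iodide.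

Step 4
Reactants: 6 2-{3-[(2E)-3-iodobut-2-en-1-yl]-4-methoxyphenyl}-1,3-dioxolane
Product: 8 2-{(2Z)-4-[5-(1,3-dioxolan-2-yl)-2-methoxyphenyl]but-2-en-2-yl}-4,4,5,5-tetramethyl-1,3,2-dioxaborolane, via alkenyllithium 7 (not isolated)
Conditions: t-BuLi (2.05 equiv), Et2O, −78 °C; iPrOBpin, −78 °C to rt; aq. NH4Cl; chromatography
Reagents that add atoms: 2-isopropoxy-4,4,5,5-tetramethyl-1,3,2-dioxaborolane, CC(C)OB1OC(C)(C)C(C)(C)O1; tert-butyllithium, [Li]C(C)(C)C (lithium of 7 only)
Why: Lithium–iodine exchange on an alkenyl iodide and trapping by a borate ester both retain olefin geometry (boron stays trans to C1', and the descriptor becomes Z only because carbon outranks boron), at −78 °C the exchange outruns deprotonation at the benzylic-allylic C1' and ortho-lithiation, and work-up with chromatography frees 8 of lithium halide.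

Step 5
Reactants: 9 tetravinylstannane
Product: 10 vinyllithium
Conditions: n-BuLi (4 equiv), pentane, rt; solid filtered under Ar, washed with pentane, dissolved in Et2O, titrated
Reagents that add atoms: n-butyllithium, [Li]CCCC
Why: Tin–lithium exchange is driven by the greater stability of the sp2 carbanion and by precipitation of vinyllithium from pentane, and it gives a reagent that has never been in contact with halide, as the coupling requires.

Step 6
Reactants: 11 isobutyraldehyde
Product: 12 2-methylprop-1-en-1-yl trifluoromethanesulfonate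
Conditions: Tf2O (1.1 equiv), 2,6-di-tert-butyl-4-methylpyridine (1.2 equiv), CH2Cl2, 0 °C to reflux; pentane, filter, distil
Reagents that add atoms: trifluoromethanesulfonic anhydride, O=S(=O)(OS(=O)(=O)C(F)(F)F)C(F)(F)F
Why: Enol triflate formation by O-triflylation of the aldehyde and loss of its single α-proton to the hindered, non-nucleophilic pyridine is standard for enolisable aldehydes, and the two identical methyl groups exclude regio- and geometric isomers.

Step 7
Reactants: 8 2-{(2Z)-4-[5-(1,3-dioxolan-2-yl)-2-methoxyphenyl]but-2-en-2-yl}-4,4,5,5-tetramethyl-1,3,2-dioxaborolane; 10 vinyllithium; 12 2-methylprop-1-en-1-yl trifluoromethanesulfonate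
Product: 14 2-{(2E,4R)-1-[5-(1,3-dioxolan-2-yl)-2-methoxyphenyl]-3,7-dimethylocta-2,6-dien-4-yl}-4,4,5,5-tetramethyl-1,3,2-dioxaborolane, via lithium bis(alkenyl)borate 13 (not isolated)
Conditions: 8, 10 (1.0 equiv), Et2O, 0 °C to rt; evaporate; Pd(OAc)2 (3 mol %), (Sp,S'p)-1,1'-bis[bis(3,5-dimethylphenyl)phosphino]-2,2'-bis[(R)-α-(dimethylamino)benzyl]ferrocene (3.6 mol %), 12 (1.2 equiv), THF, 60 °C; short silica plug
Reagents that add atoms: none
Why: Vinyllithium 10 adds to the vacant boron orbital of 8 to give bis(alkenyl)borate 13, while zerovalent palladium formed from Pd(OAc)2 and the bisphosphine inserts into the C–O bond of 12 to give a cationic divalent 2-methylpropenylpalladium whose open site binds the unsubstituted vinyl group of 13. That π-activation sets off a 1,2-metallate shift in which the butenyl group moves from boron to the adjacent carbon anti to palladium (C3'–C4', olefin geometry retained), and the resulting β-boryl alkylpalladium reductively eliminates to join C5' to C6'. The closest known reaction type is the enantioselective palladium-catalysed conjunctive cross-coupling of non-symmetric bis(alkenyl)borates with aryl or alkenyl triflates, which gives α-chiral allylboronates; no ring is closed here. C4', the only new stereocentre, is controlled by the chiral ferrocenyl bisphosphine, which decides the vinyl face that palladium occupies and hence, through the anti shift, the face that receives the migrating group. Site selectivity (vinyl as acceptor, butenyl as migrating group) rests on the steric gap between CH=CH2 and the trisubstituted C2'=C3' alkene, which also keeps that alkene and the new C6'=C7' alkene out of further reaction. Preference for the conjunctive path over direct Suzuki–Miyaura transfer and over β-hydride elimination rests on the halide-free medium (tin-derived 10, chromatographed 8, triflate leaving group), which keeps palladium cationic, and on the wide bite angle of the ligand, which speeds reductive elimination.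

Step 8
Reactants: 14 2-{(2E,4R)-1-[5-(1,3-dioxolan-2-yl)-2-methoxyphenyl]-3,7-dimethylocta-2,6-dien-4-yl}-4,4,5,5-tetramethyl-1,3,2-dioxaborolane
Product: 15 (2E,4R)-1-[5-(1,3-dioxolan-2-yl)-2-methoxyphenyl]-3,7-dimethylocta-2,6-dien-4-ol
Conditions: 3 M aq. NaOH, 30 % H2O2, THF, 0 °C to rt
Reagents that add atoms: hydrogen peroxide, OO
Why: In the boronate oxidation hydroperoxide adds to boron and C4' migrates from boron to oxygen with retention, so the 4R configuration carries over, while the acetal and both trisubstituted alkenes are inert to basic peroxide.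

Step 9
Reactants: 15 (2E,4R)-1-[5-(1,3-dioxolan-2-yl)-2-methoxyphenyl]-3,7-dimethylocta-2,6-dien-4-ol
Product: 16 (2E,4R)-1-[5-(1,3-dioxolan-2-yl)-2-methoxyphenyl]-3,7-dimethylocta-2,6-dien-4-yl acetate
Conditions: Ac2O, Et3N, DMAP (cat.), CH2Cl2, 0 °C to rt
Reagents that add atoms: acetic anhydride, CC(=O)OC(C)=O
Why: DMAP-catalysed acyl transfer acetylates the secondary allylic alcohol under basic conditions that cannot ionise the C4'–O bond, so configuration and olefin position are kept.

Step 10
Reactants: 16 (2E,4R)-1-[5-(1,3-dioxolan-2-yl)-2-methoxyphenyl]-3,7-dimethylocta-2,6-dien-4-yl acetate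
Product: 17 (2E,4R)-1-(5-formyl-2-methoxyphenyl)-3,7-dimethylocta-2,6-dien-4-yl acetate
Conditions: PPTS (cat.), acetone–H2O, rt to 40 °C
Reagents that add atoms: water, O
Why: In this acid-catalysed acetal hydrolysis the p-methoxy group stabilises the benzylic oxocarbenium ion so well that the weak acid PPTS suffices, which leaves the allylic acetate, the skipped diene and C4' untouched.

Step 11
Reactants: 17 (2E,4R)-1-(5-formyl-2-methoxyphenyl)-3,7-dimethylocta-2,6-dien-4-yl acetate; 18 malonic acid
Product: 20 (2E)-3-{3-[(2E,4R)-4-acetoxy-3,7-dimethylocta-2,6-dien-1-yl]-4-methoxyphenyl}prop-2-enoic acid, via arylidenemalonic acid 19 (not isolated)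
Conditions: 18 (2 equiv), pyridine, piperidine (0.1 equiv), 80 °C; cold aq. citric acid work-up
Reagents that add atoms: none
Why: In the Knoevenagel–Doebner condensation amine-catalysed condensation gives 19, which loses CO2 in warm pyridine to the thermodynamically favoured E-cinnamic acid directly as the free acid, so no ester hydrolysis has to compete with the acetate and C4' lies far from any acidic site.

Compound list
1 | 3-(chloromethyl)-4-methoxybenzaldehyde | COc1ccc(C=O)cc1CCl | starting material
2 | 2-[3-(chloromethyl)-4-methoxyphenyl]-1,3-dioxolane | COc1ccc(C2OCCO2)cc1CCl | intermediate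
3 | prop-1-yn-1-ylmagnesium bromide | CC#C[Mg]Br | starting material
4 | 2-[3-(but-2-yn-1-yl)-4-methoxyphenyl]-1,3-dioxolane | COc1ccc(C2OCCO2)cc1CC#CC | intermediate
5 | chloro{(2E)-4-[5-(1,3-dioxolan-2-yl)-2-methoxyphenyl]but-2-en-2-yl}bis(cyclopentadienyl)zirconium (Cp rings drawn σ-bonded in the string) | COc1ccc(C2OCCO2)cc1C/C=C(\C)[Zr](Cl)(C1C=CC=C1)C1C=CC=C1 | intermediate
6 | 2-{3-[(2E)-3-iodobut-2-en-1-yl]-4-methoxyphenyl}-1,3-dioxolane | COc1ccc(C2OCCO2)cc1C/C=C(\C)I | intermediate
7 | (2Z)-4-[5-(1,3-dioxolan-2-yl)-2-methoxyphenyl]but-2-en-2-yllithium (lithium trans to the benzylic CH2) | COc1ccc(C2OCCO2)cc1C/C=C(\C)[Li] | intermediate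
8 | 2-{(2Z)-4-[5-(1,3-dioxolan-2-yl)-2-methoxyphenyl]but-2-en-2-yl}-4,4,5,5-tetramethyl-1,3,2-dioxaborolane (boron trans to the benzylic CH2; Z because carbon outranks boron) | COc1ccc(C2OCCO2)cc1C/C=C(\C)B1OC(C)(C)C(C)(C)O1 | intermediate
9 | tetravinylstannane | C=C[Sn](C=C)(C=C)C=C | starting material
10 | vinyllithium | [Li]C=C | intermediate
11 | isobutyraldehyde | CC(C)C=O | starting material
12 | 2-methylprop-1-en-1-yl trifluoromethanesulfonate | CC(C)=COS(=O)(=O)C(F)(F)F | intermediate
13 | lithium {(2Z)-4-[5-(1,3-dioxolan-2-yl)-2-methoxyphenyl]but-2-en-2-yl}(ethenyl)(pinacolato)borate | [Li+].COc1ccc(C2OCCO2)cc1C/C=C(\C)[B-]1(C=C)OC(C)(C)C(C)(C)O1 | intermediate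
14 | 2-{(2E,4R)-1-[5-(1,3-dioxolan-2-yl)-2-methoxyphenyl]-3,7-dimethylocta-2,6-dien-4-yl}-4,4,5,5-tetramethyl-1,3,2-dioxaborolane | COc1ccc(C2OCCO2)cc1C/C=C(\C)[C@@H](CC=C(C)C)B1OC(C)(C)C(C)(C)O1 | intermediate
15 | (2E,4R)-1-[5-(1,3-dioxolan-2-yl)-2-methoxyphenyl]-3,7-dimethylocta-2,6-dien-4-ol | COc1ccc(C2OCCO2)cc1C/C=C(\C)[C@@H](CC=C(C)C)O | intermediate
16 | (2E,4R)-1-[5-(1,3-dioxolan-2-yl)-2-methoxyphenyl]-3,7-dimethylocta-2,6-dien-4-yl acetate | COc1ccc(C2OCCO2)cc1C/C=C(\C)[C@@H](CC=C(C)C)OC(C)=O | intermediate
17 | (2E,4R)-1-(5-formyl-2-methoxyphenyl)-3,7-dimethylocta-2,6-dien-4-yl acetate | COc1ccc(C=O)cc1C/C=C(\C)[C@@H](CC=C(C)C)OC(C)=O | intermediate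
18 | malonic acid | OC(=O)CC(=O)O | starting material
19 | 2-({3-[(2E,4R)-4-acetoxy-3,7-dimethylocta-2,6-dien-1-yl]-4-methoxyphenyl}methylidene)propanedioic acid | COc1ccc(C=C(C(=O)O)C(=O)O)cc1C/C=C(\C)[C@@H](CC=C(C)C)OC(C)=O | intermediate
20 | (2E)-3-{3-[(2E,4R)-4-acetoxy-3,7-dimethylocta-2,6-dien-1-yl]-4-methoxyphenyl}prop-2-enoic acid (CNP0206859.1) | COc1ccc(/C=C/C(=O)O)cc1C/C=C(\C)[C@@H](CC=C(C)C)OC(C)=O | target

Total step count: 11 (steps 5 and 6 are one-step side branches).
Longest linear sequence: 9 steps (1 → 2 → 4 → 6 → 8 → 14 → 15 → 16 → 17 → 20).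

Steps most likely to fail

1. Step 7. The α-branched butenyl group may migrate slowly. Direct transfer of a boron-bound alkenyl group to palladium or β-hydride elimination could then take over, and facial selectivity could erode. The fallback is a reagent-controlled lithiation–borylation that sets out from 8 and comes back at 14.
- Commercial 4-methylpent-3-en-1-ol is carbamoylated (iPr2NCOCl, Et3N, reflux) to 4-methylpent-3-en-1-yl N,N-diisopropylcarbamate F1.
- s-BuLi with (−)-sparteine in Et2O at −78 °C removes the pro-S proton next to oxygen and gives the configurationally stable (1S)-1-lithio-4-methylpent-3-en-1-yl N,N-diisopropylcarbamate F2.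
- Boronate 8 is added and captures the carbanion with retention as the lithium carbamoyloxyalkyl boronate complex F3.
- MgBr2·OEt2 and warming to reflux bring about the 1,2-shift of the butenyl group with inversion at carbon and loss of the carbamate, which should give 14 with the 4R configuration.
- In this variant C5'–C6' is bought with the alcohol, and stereocontrol passes from the catalyst to the diamine.

2. Step 3. The steric difference between CH2Ar and CH3 is modest, so Zr–H addition may be poorly regioselective, and prolonged warming may cause over-reduction. The fallback sets out from 2 and comes back at 8, replacing steps 2 to 4.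
- Compound 2 is coupled with vinylmagnesium bromide (CuBr·SMe2 cat., THF) to 2-[4-methoxy-3-(prop-2-en-1-yl)phenyl]-1,3-dioxolane F4.
- F4 undergoes olefin cross-metathesis with commercial isopropenylboronic acid pinacol ester. The conditions are second-generation Grubbs catalyst RuCl2(=CHPh)(PCy3)(H2IMes), CH2Cl2, 40 °C, with 1,4-benzoquinone to suppress migration of the allyl double bond.
- The position of boron is then fixed by the reagent rather than by a hydrometalation. Thermodynamic control should place the benzylic CH2 trans to the bulky boronate, which is the geometry of 8.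

3. Step 11. Hot pyridine with piperidine may cause loss of the acetate by aminolysis or elimination while the electron-rich aldehyde condenses slowly. The fallback installs the acetate last; it sets out from 15 and comes back at 20.
- The dioxolane of 15 is hydrolysed (PPTS, acetone–H2O) to 3-[(2E,4R)-4-hydroxy-3,7-dimethylocta-2,6-dien-1-yl]-4-methoxybenzaldehyde F5.
- Knoevenagel–Doebner condensation with 18 passes through the hydroxy arylidenemalonic acid F6 to (2E)-3-{3-[(2E,4R)-4-hydroxy-3,7-dimethylocta-2,6-dien-1-yl]-4-methoxyphenyl}prop-2-enoic acid F7.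
- Excess Ac2O in pyridine with DMAP acetylates the alcohol and turns the acid into the acetic cinnamic mixed anhydride F8.
- Stirring with aqueous NaHCO3–THF hydrolyses F8 selectively to 20.

Further compounds
F1 | step 7 | 4-methylpent-3-en-1-yl N,N-diisopropylcarbamate | CC(C)=CCCOC(=O)N(C(C)C)C(C)C
F2 | step 7 | (1S)-1-lithio-4-methylpent-3-en-1-yl N,N-diisopropylcarbamate (as its sparteine complex) | [Li][C@@H](CC=C(C)C)OC(=O)N(C(C)C)C(C)C
F3 | step 7 | lithium [(1S)-1-(diisopropylcarbamoyloxy)-4-methylpent-3-en-1-yl]{(2Z)-4-[5-(1,3-dioxolan-2-yl)-2-methoxyphenyl]but-2-en-2-yl}(pinacolato)borate | [Li+].COc1ccc(C2OCCO2)cc1C/C=C(\C)[B-]1([C@@H](CC=C(C)C)OC(=O)N(C(C)C)C(C)C)OC(C)(C)C(C)(C)O1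
F4 | step 3 | 2-[4-methoxy-3-(prop-2-en-1-yl)phenyl]-1,3-dioxolane | COc1ccc(C2OCCO2)cc1CC=C
F5 | step 11 | 3-[(2E,4R)-4-hydroxy-3,7-dimethylocta-2,6-dien-1-yl]-4-methoxybenzaldehyde | COc1ccc(C=O)cc1C/C=C(\C)[C@@H](CC=C(C)C)O
F6 | step 11 | 2-({3-[(2E,4R)-4-hydroxy-3,7-dimethylocta-2,6-dien-1-yl]-4-methoxyphenyl}methylidene)propanedioic acid | COc1ccc(C=C(C(=O)O)C(=O)O)cc1C/C=C(\C)[C@@H](CC=C(C)C)O
F7 | step 11 | (2E)-3-{3-[(2E,4R)-4-hydroxy-3,7-dimethylocta-2,6-dien-1-yl]-4-methoxyphenyl}prop-2-enoic acid | COc1ccc(/C=C/C(=O)O)cc1C/C=C(\C)[C@@H](CC=C(C)C)O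
F8 | step 11 | acetic (2E)-3-{3-[(2E,4R)-4-acetoxy-3,7-dimethylocta-2,6-dien-1-yl]-4-methoxyphenyl}prop-2-enoic anhydride | COc1ccc(/C=C/C(=O)OC(C)=O)cc1C/C=C(\C)[C@@H](CC=C(C)C)OC(C)=O
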